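**Retrosynthetic overview**

1. Rings: A benzene, B dihydrofuran, C cyclohexanone, D the 20-membered spermidine bis-lactam (dibenzofuran numbering: quaternary C9b, O-bearing C4a, ketone C3, aryl arm on C8). The last disconnection, one operation, cuts the CH2–NH bond at the butyl end of the spermidine bridge (aldehyde + primary amine, ring D) together with the O–C4a bond (retro-oxa-Michael, ring B). This leads back to a monocyclic (S)-4-aryl-4-alkenylcyclohex-2-enone whose phenol, amine and aldehyde carry only acid-labile masks.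
2. Enabling feature: the ring B oxygen sits on C4a, β to the C3 ketone of ring C, and its aryl group hangs on the neighbouring quaternary C9b (a β-aryloxy ketone that can only close cis). The secondary amine nitrogen is bonded to the terminal CH2 of a four-carbon chain from the acrylamide nitrogen, i.e. the carbonyl carbon of a 4-amidobutanal.
3. Both (Z)-acrylamides: Z-selective Horner–Wadsworth–Emmons olefinations with diphenyl phosphonoacetamides that already carry the C4 and C3 halves of spermidine. The two aldehydes come from the nitrile on C9b and, later, from the aryl bromide (Pd-catalysed formylation).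
4. Quaternary stereocentre: enantiotopos-selective deprotonation of an achiral 4-aryl-4-cyanocyclohexanone by a chiral lithium amide. The silyl enol ether stores the choice, masks the ketone and becomes the enone (Saegusa–Ito) just before the key step.
5. Order of ring formation: ring A bought; ring C by double Michael addition/Dieckmann condensation; rings B and D together in the key step.

Key step: step 13

Assumption: the lithium (R,R)-bis(1-phenylethyl)amide is taken to select between the enantiotopic α-CH2 groups of the 4-aryl-4-cyanocyclohexanone (aryl equatorial) in the sense known for 4-substituted cyclohexanones; should the opposite sense be found, the (S,S)-amide is used and nothing else changes.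

**Route**

Step 1
Reactants: 1 2-(5-bromo-2-methoxyphenyl)acetonitrile
Product: 2 2-(5-bromo-2-hydroxyphenyl)acetonitrile
Conditions: BBr3, CH2Cl2, −78 °C to 0 °C; H2O
Reagents that add atoms: none
Why: Lewis-acid cleavage of the aryl methyl ether (BBr3 demethylation) frees the phenol so that the methyl group can be exchanged for an acid-labile mask, the nitrile and aryl bromide being inert at low temperature.

Step 2
Reactants: 2 2-(5-bromo-2-hydroxyphenyl)acetonitrile
Product: 3 2-(5-bromo-2-tert-butoxyphenyl)acetonitrile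
Conditions: isobutene (excess), TfOH (cat.), CH2Cl2, −78 °C; Et3N quench
Reagents that add atoms: isobutene (2-methylpropene), CC(C)=C
Why: Acid-catalysed kinetic O-alkylation of the phenol with isobutene at low temperature should install a tert-butyl ether that withstands the bases, hydride and palladium steps ahead and falls off in TFA together with the other masks.

Step 3
Reactants: 3 2-(5-bromo-2-tert-butoxyphenyl)acetonitrile; 4 methyl acrylate (two equivalents are consumed)
Product: 6 racemic methyl 5-(5-bromo-2-tert-butoxyphenyl)-5-cyano-2-oxocyclohexane-1-carboxylate, via bis-Michael diester 5 (not isolated)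
Conditions: 4 (2.1 equiv), t-BuOK, THF, 0 °C to rt; AcOH quench
Reagents that add atoms: methyl acrylate (the second equivalent of 4), C=CC(=O)OC
Why: Double Michael addition of the arylacetonitrile anion to two equivalents of methyl acrylate followed in the same pot by Dieckmann condensation of the resulting diester (loss of methanol) should build ring C around the future quaternary carbon; no stereocentre of the target is set here.

Step 4
Reactants: 6 racemic methyl 5-(5-bromo-2-tert-butoxyphenyl)-5-cyano-2-oxocyclohexane-1-carboxylate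
Product: 7 1-(5-bromo-2-tert-butoxyphenyl)-4-oxocyclohexane-1-carbonitrile
Conditions: NaCl, DMSO/H2O, 150 °C
Reagents that add atoms: none
Why: Krapcho decarboxylation removes the ester under neutral conditions that spare the nitrile and the tert-butyl ether and should give the achiral, mirror-symmetric ketone.

Step 5
Reactants: 7 1-(5-bromo-2-tert-butoxyphenyl)-4-oxocyclohexane-1-carbonitrile
Product: 9 (1R)-1-(5-bromo-2-tert-butoxyphenyl)-4-[(tert-butyldimethylsilyl)oxy]cyclohex-3-ene-1-carbonitrile, via lithium enolate 8 (not isolated)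
Conditions: (R,R)-bis(1-phenylethyl)amine hydrochloride, n-BuLi (2 equiv), THF, −78 °C; 7; then TBSOTf, −78 °C; Et3N, aq. NaHCO3 work-up
Reagents that add atoms: tert-butyldimethylsilyl trifluoromethanesulfonate (TBSOTf), CC(C)(C)[Si](C)(C)OS(=O)(=O)C(F)(F)F
Why: Enantiotopos-selective deprotonation of a 4,4-disubstituted cyclohexanone by a C2-symmetric chiral lithium amide in the presence of LiCl, then O-silylation of the enolate, should make the quaternary carbon stereogenic (R descriptor here): the base removes one of the two enantiotopic axial α-protons of the chair with the aryl group equatorial, and the position of the enol ether double bond stores that choice while masking the ketone.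

Step 6
Reactants: 9 (1R)-1-(5-bromo-2-tert-butoxyphenyl)-4-[(tert-butyldimethylsilyl)oxy]cyclohex-3-ene-1-carbonitrile
Product: 11 (1R)-1-(5-bromo-2-tert-butoxyphenyl)-4-[(tert-butyldimethylsilyl)oxy]cyclohex-3-ene-1-carbaldehyde, via aldimine 10 (not isolated)
Conditions: i-Bu2AlH, toluene, −78 °C; aq. potassium sodium tartrate, then moist SiO2, 0 °C
Reagents that add atoms: water, O
Why: Partial reduction of the hindered tertiary nitrile with i-Bu2AlH stops at the N-aluminio imine, which is hydrolysed on work-up to the non-enolisable aldehyde, while the silyl enol ether, aryl bromide and tert-butyl ether should be inert.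

Step 7
Reactants: 12 2-(diphenoxyphosphoryl)acetic acid; 13 4,4-diethoxybutan-1-amine
Product: 14 diphenyl {2-[(4,4-diethoxybutyl)amino]-2-oxoethyl}phosphonate
Conditions: DCC, HOBt (cat.), CH2Cl2, 0 °C to rt
Reagents that add atoms: none
Why: Carbodiimide amide coupling of the phosphonoacetic acid with the primary amine should give the olefination reagent that carries the C4 half of the spermidine chain with its terminal carbon as a masked aldehyde.

Step 8
Reactants: 11 (1R)-1-(5-bromo-2-tert-butoxyphenyl)-4-[(tert-butyldimethylsilyl)oxy]cyclohex-3-ene-1-carbaldehyde; 14 diphenyl {2-[(4,4-diethoxybutyl)amino]-2-oxoethyl}phosphonate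
Product: 15 (2Z)-3-[(1S)-1-(5-bromo-2-tert-butoxyphenyl)-4-[(tert-butyldimethylsilyl)oxy]cyclohex-3-en-1-yl]-N-(4,4-diethoxybutyl)prop-2-enamide
Conditions: 14, t-BuOK (slightly less than 14), THF, −78 °C; then 11, −78 °C to 0 °C
Reagents that add atoms: none
Why: Z-selective Horner–Wadsworth–Emmons olefination with a diaryl phosphonoacetamide (the electron-poor aryloxy groups make collapse of the kinetically formed syn adduct fast and irreversible) should give the (Z)-acrylamide on the quaternary carbon; the aldehyde has no α-hydrogen, and the carbanion is formed before the aldehyde is added so that no free alkoxide meets the silyl enol ether.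

Step 9
Reactants: 15 (2Z)-3-[(1S)-1-(5-bromo-2-tert-butoxyphenyl)-4-[(tert-butyldimethylsilyl)oxy]cyclohex-3-en-1-yl]-N-(4,4-diethoxybutyl)prop-2-enamide
Product: 16 (2Z)-3-[(1S)-1-(2-tert-butoxy-5-formylphenyl)-4-[(tert-butyldimethylsilyl)oxy]cyclohex-3-en-1-yl]-N-(4,4-diethoxybutyl)prop-2-enamide
Conditions: Pd(OAc)2 (cat.), n-BuP(1-adamantyl)2 (cat.), TMEDA, CO/H2 (1:1, 5 bar), toluene, 100 °C
Reagents that add atoms: carbon monoxide, [C-]#[O+]
Why: Palladium-catalysed reductive carbonylation (formylation) of the aryl bromide with synthesis gas should turn the bromide para to the ether oxygen into the aldehyde under amine-buffered conditions that the acetal, silyl enol ether and amide tolerate.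

Step 10
Reactants: 12 2-(diphenoxyphosphoryl)acetic acid; 17 tert-butyl N-(3-aminopropyl)carbamate
Product: 18 tert-butyl N-(3-{[2-(diphenoxyphosphoryl)acetyl]amino}propyl)carbamate
Conditions: DCC, HOBt (cat.), CH2Cl2, 0 °C to rt
Reagents that add atoms: none
Why: Carbodiimide amide coupling as in step 7 should give the second olefination reagent, which carries the C3 half of the spermidine chain with its terminal nitrogen as the Boc carbamate.

Step 11
Reactants: 16 (2Z)-3-[(1S)-1-(2-tert-butoxy-5-formylphenyl)-4-[(tert-butyldimethylsilyl)oxy]cyclohex-3-en-1-yl]-N-(4,4-diethoxybutyl)prop-2-enamide; 18 tert-butyl N-(3-{[2-(diphenoxyphosphoryl)acetyl]amino}propyl)carbamate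
Product: 19 tert-butyl N-{3-[(2Z)-3-{4-tert-butoxy-3-[(1S)-4-[(tert-butyldimethylsilyl)oxy]-1-{(1Z)-3-[(4,4-diethoxybutyl)amino]-3-oxoprop-1-en-1-yl}cyclohex-3-en-1-yl]phenyl}prop-2-enamido]propyl}carbamate
Conditions: 18, t-BuOK, THF, −78 °C; then 16, −78 °C to −20 °C
Reagents that add atoms: none
Why: A second Z-selective Horner–Wadsworth–Emmons olefination with the diaryl phosphonoacetamide, now on the aromatic aldehyde, should give the (Z)-cinnamamide, the phosphonate CH2 being deprotonated in preference to the NH groups.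

Step 12
Reactants: 19 tert-butyl N-{3-[(2Z)-3-{4-tert-butoxy-3-[(1S)-4-[(tert-butyldimethylsilyl)oxy]-1-{(1Z)-3-[(4,4-diethoxybutyl)amino]-3-oxoprop-1-en-1-yl}cyclohex-3-en-1-yl]phenyl}prop-2-enamido]propyl}carbamate
Product: 20 tert-butyl N-{3-[(2Z)-3-{4-tert-butoxy-3-[(1S)-1-{(1Z)-3-[(4,4-diethoxybutyl)amino]-3-oxoprop-1-en-1-yl}-4-oxocyclohex-2-en-1-yl]phenyl}prop-2-enamido]propyl}carbamate
Conditions: Pd(OAc)2 (1.2 equiv), MeCN, rt
Reagents that add atoms: none
Why: Saegusa–Ito oxidation (palladium enolate, then β-hydride elimination) should turn the silyl enol ether into the enone on exactly the side chosen in step 5, so that the quaternary carbon keeps its configuration and the enone appears only one step before it is used.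

Step 13
Reactants: 20 tert-butyl N-{3-[(2Z)-3-{4-tert-butoxy-3-[(1S)-1-{(1Z)-3-[(4,4-diethoxybutyl)amino]-3-oxoprop-1-en-1-yl}-4-oxocyclohex-2-en-1-yl]phenyl}prop-2-enamido]propyl}carbamate
Product: 24 CNP0415009.2 (target macrocycle), via deprotected enone 21 (not isolated), via tricyclic amino aldehyde 22 (not isolated), via macrocyclic aldimine 23 (not isolated)
Conditions: TFA/H2O (9:1), 0 °C to rt; evaporate; MeCN (1 mM), NaOAc, AcOH, 4 Å MS, rt; then NaBH(OAc)3, rt
Reagents that add atoms: none
Why: Aqueous TFA removes the three acid-labile masks of 20 together (aryl tert-butyl ether, Boc, diethyl acetal) to give 21, whose phenol adds to the β-carbon of the cyclohexenone (oxa-Michael addition, the same event that follows phenol coupling in the presumed biosynthesis) to give 22; after dilution and acetate buffering the primary amine condenses with the aldehyde to the macrocyclic aldimine 23, and NaBH(OAc)3 reduces it, so that the bond between the butyl-terminal CH2 and the secondary amine nitrogen is the ring-closing bond. The closest known reaction types are the spontaneous phenol-to-enone closure that forms cis-hexahydrodibenzofuranones and the macrocyclising intramolecular reductive amination of amino aldehydes used for polyamine macrocycles. Ring B closes 5-exo-trig at the enone β-carbon; ring D closes as a 20-membered ring by exo attack of nitrogen on the aldehyde carbon (condensation, then hydride delivery) under high dilution. The one new stereocentre, the oxygen-bearing ring-fusion carbon C4a, is set by the quaternary carbon C9b: the phenol hangs on the aryl group of C9b and can only reach the enone face syn to that aryl group, so only the cis-fused (4aR,9bS) system should form, and because the addition is reversible and C9b is untouched the outcome is under thermodynamic as well as geometric control. The step needs the enone to win over the acrylamide on C9b as Michael acceptor (it is the far stronger acceptor and the addition is reversible), the aldehyde to win over the ring ketone (the aldimine is allowed to form before the hydride is added, and NaBH(OAc)3 reduces aldiminium ions much faster than it engages a ketone), and ring closure to win over oligomerisation (about 1 mM). The 4-amidobutanal may rest as its cyclic N-acyl hemiaminal, which is a ring–chain tautomer and remains an aldehyde source under the buffer.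

**Compound list**

1 | 2-(5-bromo-2-methoxyphenyl)acetonitrile | N#CCc1cc(Br)ccc1OC | starting material
2 | 2-(5-bromo-2-hydroxyphenyl)acetonitrile | N#CCc1cc(Br)ccc1O | intermediate
3 | 2-(5-bromo-2-tert-butoxyphenyl)acetonitrile | N#CCc1cc(Br)ccc1OC(C)(C)C | intermediate
4 | methyl acrylate | C=CC(=O)OC | starting material
5 | dimethyl 4-(5-bromo-2-tert-butoxyphenyl)-4-cyanoheptanedioate (not isolated) | COC(=O)CCC(C#N)(CCC(=O)OC)c1cc(Br)ccc1OC(C)(C)C | intermediate
6 | methyl 5-(5-bromo-2-tert-butoxyphenyl)-5-cyano-2-oxocyclohexane-1-carboxylate (racemic; keto and enol forms) | COC(=O)C1CC(C#N)(c2cc(Br)ccc2OC(C)(C)C)CCC1=O | intermediate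
7 | 1-(5-bromo-2-tert-butoxyphenyl)-4-oxocyclohexane-1-carbonitrile (achiral) | N#CC1(c2cc(Br)ccc2OC(C)(C)C)CCC(=O)CC1 | intermediate
8 | lithium (4R)-4-(5-bromo-2-tert-butoxyphenyl)-4-cyanocyclohex-1-en-1-olate (not isolated) | [Li]OC1=CC[C@@](C#N)(c2cc(Br)ccc2OC(C)(C)C)CC1 | intermediate
9 | (1R)-1-(5-bromo-2-tert-butoxyphenyl)-4-[(tert-butyldimethylsilyl)oxy]cyclohex-3-ene-1-carbonitrile | CC(C)(C)[Si](C)(C)OC1=CC[C@@](C#N)(c2cc(Br)ccc2OC(C)(C)C)CC1 | intermediate
10 | 1-[(1R)-1-(5-bromo-2-tert-butoxyphenyl)-4-[(tert-butyldimethylsilyl)oxy]cyclohex-3-en-1-yl]methanimine (not isolated) | CC(C)(C)[Si](C)(C)OC1=CC[C@@](C=N)(c2cc(Br)ccc2OC(C)(C)C)CC1 | intermediate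
11 | (1R)-1-(5-bromo-2-tert-butoxyphenyl)-4-[(tert-butyldimethylsilyl)oxy]cyclohex-3-ene-1-carbaldehyde | CC(C)(C)[Si](C)(C)OC1=CC[C@@](C=O)(c2cc(Br)ccc2OC(C)(C)C)CC1 | intermediate
12 | 2-(diphenoxyphosphoryl)acetic acid | OC(=O)CP(=O)(Oc1ccccc1)Oc1ccccc1 | starting material
13 | 4,4-diethoxybutan-1-amine | NCCCC(OCC)OCC | starting material
14 | diphenyl {2-[(4,4-diethoxybutyl)amino]-2-oxoethyl}phosphonate | CCOC(CCCNC(=O)CP(=O)(Oc1ccccc1)Oc1ccccc1)OCC | intermediate
15 | (2Z)-3-[(1S)-1-(5-bromo-2-tert-butoxyphenyl)-4-[(tert-butyldimethylsilyl)oxy]cyclohex-3-en-1-yl]-N-(4,4-diethoxybutyl)prop-2-enamide | CC(C)(C)[Si](C)(C)OC1=CC[C@@](/C=C\C(=O)NCCCC(OCC)OCC)(c2cc(Br)ccc2OC(C)(C)C)CC1 | intermediate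
16 | (2Z)-3-[(1S)-1-(2-tert-butoxy-5-formylphenyl)-4-[(tert-butyldimethylsilyl)oxy]cyclohex-3-en-1-yl]-N-(4,4-diethoxybutyl)prop-2-enamide | CC(C)(C)[Si](C)(C)OC1=CC[C@@](/C=C\C(=O)NCCCC(OCC)OCC)(c2cc(C=O)ccc2OC(C)(C)C)CC1 | intermediate
17 | tert-butyl N-(3-aminopropyl)carbamate | NCCCNC(=O)OC(C)(C)C | starting material
18 | tert-butyl N-(3-{[2-(diphenoxyphosphoryl)acetyl]amino}propyl)carbamate | CC(C)(C)OC(=O)NCCCNC(=O)CP(=O)(Oc1ccccc1)Oc1ccccc1 | intermediate
19 | tert-butyl N-{3-[(2Z)-3-{4-tert-butoxy-3-[(1S)-4-[(tert-butyldimethylsilyl)oxy]-1-{(1Z)-3-[(4,4-diethoxybutyl)amino]-3-oxoprop-1-en-1-yl}cyclohex-3-en-1-yl]phenyl}prop-2-enamido]propyl}carbamate | CC(C)(C)[Si](C)(C)OC1=CC[C@@](/C=C\C(=O)NCCCC(OCC)OCC)(c2cc(/C=C\C(=O)NCCCNC(=O)OC(C)(C)C)ccc2OC(C)(C)C)CC1 | intermediate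
20 | tert-butyl N-{3-[(2Z)-3-{4-tert-butoxy-3-[(1S)-1-{(1Z)-3-[(4,4-diethoxybutyl)amino]-3-oxoprop-1-en-1-yl}-4-oxocyclohex-2-en-1-yl]phenyl}prop-2-enamido]propyl}carbamate | O=C1CC[C@](/C=C\C(=O)NCCCC(OCC)OCC)(c2cc(/C=C\C(=O)NCCCNC(=O)OC(C)(C)C)ccc2OC(C)(C)C)C=C1 | intermediate
21 | (2Z)-N-(3-aminopropyl)-3-{4-hydroxy-3-[(1S)-4-oxo-1-{(1Z)-3-oxo-3-[(4-oxobutyl)amino]prop-1-en-1-yl}cyclohex-2-en-1-yl]phenyl}prop-2-enamide (not isolated) | O=C1CC[C@](/C=C\C(=O)NCCCC=O)(c2cc(/C=C\C(=O)NCCCN)ccc2O)C=C1 | intermediate
22 | (2Z)-N-(3-aminopropyl)-3-[(4aR,9bS)-3-oxo-9b-{(1Z)-3-oxo-3-[(4-oxobutyl)amino]prop-1-en-1-yl}-1,2,3,4,4a,9b-hexahydrodibenzo[b,d]furan-8-yl]prop-2-enamide (not isolated) | O=C1CC[C@]2(/C=C\C(=O)NCCCC=O)c3cc(/C=C\C(=O)NCCCN)ccc3O[C@@H]2C1 | intermediate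
23 | macrocyclic aldimine: the target with C=N in place of the butyl CH2–NH bond, (4aR,9bS), both acrylamides Z (not isolated) | O=C1CC[C@]23/C=C\C(=O)NCCCC=NCCCNC(=O)/C=C\c4ccc(c2c4)O[C@@H]3C1 | intermediate
24 | CNP0415009.2: (4aR,9bS)-3-oxo-1,2,3,4,4a,9b-hexahydrodibenzo[b,d]furan bridged from C9b to C8 by the chain (Z)-CH=CH–C(=O)–NH–(CH2)4–NH–(CH2)3–NH–C(=O)–CH=CH-(Z) | O=C1CC[C@]23/C=C\C(=O)NCCCCNCCCNC(=O)/C=C\c4ccc(c2c4)O[C@@H]3C1 | target

**Step count and risks**

Total step count: 13 (11 on the main line, plus steps 7 and 10 for the two olefination reagents).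
Longest linear sequence: 11 steps (steps 1–6, 8, 9, 11, 12, 13).

Steps most likely to fail:

Step 13 (key step). What may go wrong: under the strong acid the unveiled 4-amidobutanal is drained into its cyclic N-acyl hemiaminal or the derived enamide and no longer condenses; the free amine reacts at the ring ketone or between molecules before ring D closes; or the new secondary amine is reduced onto the ketone across the ring. The fallback uncouples the two ring closures and makes the C–N bond by an aza-Wittig reaction of an azide instead of an amine condensation. It sets out from 16. Acid 12 is coupled (DCC, CH2Cl2) with commercial 3-azidopropan-1-amine to diphenyl {2-[(3-azidopropyl)amino]-2-oxoethyl}phosphonate F1. Z-selective Horner–Wadsworth–Emmons olefination of 16 with F1 (t-BuOK, THF, −78 °C) should give the azido bis-(Z)-amide silyl enol ether F2. Saegusa–Ito oxidation (Pd(OAc)2, MeCN, rt) should give the azido enone F3. TFA/H2O (9:1) should then cleave the tert-butyl ether and the acetal and, after oxa-Michael closure, give the tricyclic azido aldehyde F4, which can be isolated because no amine is present. PPh3 in THF at high dilution converts the azide into the iminophosphorane F5, which reacts with the aldehyde only (intramolecular aza-Wittig reaction, ketone untouched at room temperature). The fallback comes back to the route at the macrocyclic aldimine 23, which NaBH(OAc)3/AcOH reduces to 24 as in step 13.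

Step 5. What may go wrong: insufficient discrimination between the enantiotopic α-methylene groups, or partial equilibration of the enolate before it is silylated, so that the enol ether is formed with low enantiomeric purity. The fallback replaces the chiral base by an enzymatic desymmetrisation of a dienone. It sets out from 7. Double dehydrogenation (IBX, DMSO, 80 °C) should give the achiral dienone 1-(5-bromo-2-tert-butoxyphenyl)-4-oxocyclohexa-2,5-diene-1-carbonitrile F6. An ene-reductase of the old yellow enzyme family (NADPH recycled by glucose/glucose dehydrogenase, pH 7 buffer, 30 °C), chosen by screening for the required sense, should reduce one of the two enantiotopic C=C bonds to the enone (1R)-1-(5-bromo-2-tert-butoxyphenyl)-4-oxocyclohex-2-ene-1-carbonitrile F7. Conjugate reduction with Li(s-Bu)3BH (THF, −78 °C) and trapping of the regio-defined enolate with TBSOTf comes back to the route at 9.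

Step 9. What may go wrong: Z to E isomerisation of the acrylamide by hydridopalladium species at 100 °C, or reduction of the aryl bromide to the arene instead of carbonylation. The fallback brings in the (Z)-cinnamamide as a preformed (Z)-vinyl iodide by cross-coupling, with no aldehyde and no second olefination. It sets out from 15. Miyaura borylation (B2pin2, Pd(dppf)Cl2, KOAc, dioxane, 80 °C) should give the aryl pinacol boronate F8. Commercial (Z)-3-iodoacrylic acid is coupled (DCC, CH2Cl2) with 17 to tert-butyl N-{3-[(2Z)-3-iodoprop-2-enamido]propyl}carbamate F9. Suzuki–Miyaura coupling of F8 with F9 (Pd(PPh3)4, K3PO4, THF/H2O, 40 °C), which should proceed with retention of the alkene geometry, comes back to the route at 19, so that 16, 18 and steps 10 and 11 are not needed.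

Further compounds
F1 | step 13 | diphenyl {2-[(3-azidopropyl)amino]-2-oxoethyl}phosphonate | [N-]=[N+]=NCCCNC(=O)CP(=O)(Oc1ccccc1)Oc1ccccc1
F2 | step 13 | (2Z)-N-(3-azidopropyl)-3-{4-tert-butoxy-3-[(1S)-4-[(tert-butyldimethylsilyl)oxy]-1-{(1Z)-3-[(4,4-diethoxybutyl)amino]-3-oxoprop-1-en-1-yl}cyclohex-3-en-1-yl]phenyl}prop-2-enamide | CC(C)(C)[Si](C)(C)OC1=CC[C@@](/C=C\C(=O)NCCCC(OCC)OCC)(c2cc(/C=C\C(=O)NCCCN=[N+]=[N-])ccc2OC(C)(C)C)CC1
F3 | step 13 | (2Z)-N-(3-azidopropyl)-3-{4-tert-butoxy-3-[(1S)-1-{(1Z)-3-[(4,4-diethoxybutyl)amino]-3-oxoprop-1-en-1-yl}-4-oxocyclohex-2-en-1-yl]phenyl}prop-2-enamide | O=C1CC[C@](/C=C\C(=O)NCCCC(OCC)OCC)(c2cc(/C=C\C(=O)NCCCN=[N+]=[N-])ccc2OC(C)(C)C)C=C1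
F4 | step 13 | (2Z)-N-(3-azidopropyl)-3-[(4aR,9bS)-3-oxo-9b-{(1Z)-3-oxo-3-[(4-oxobutyl)amino]prop-1-en-1-yl}-1,2,3,4,4a,9b-hexahydrodibenzo[b,d]furan-8-yl]prop-2-enamide | O=C1CC[C@]2(/C=C\C(=O)NCCCC=O)c3cc(/C=C\C(=O)NCCCN=[N+]=[N-])ccc3O[C@@H]2C1
F5 | step 13 | (2Z)-3-[(4aR,9bS)-3-oxo-9b-{(1Z)-3-oxo-3-[(4-oxobutyl)amino]prop-1-en-1-yl}-1,2,3,4,4a,9b-hexahydrodibenzo[b,d]furan-8-yl]-N-{3-[(triphenyl-λ5-phosphanylidene)amino]propyl}prop-2-enamide | O=C1CC[C@]2(/C=C\C(=O)NCCCC=O)c3cc(/C=C\C(=O)NCCCN=P(c4ccccc4)(c4ccccc4)c4ccccc4)ccc3O[C@@H]2C1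
F6 | step 5 | 1-(5-bromo-2-tert-butoxyphenyl)-4-oxocyclohexa-2,5-diene-1-carbonitrile | N#CC1(c2cc(Br)ccc2OC(C)(C)C)C=CC(=O)C=C1
F7 | step 5 | (1R)-1-(5-bromo-2-tert-butoxyphenyl)-4-oxocyclohex-2-ene-1-carbonitrile | O=C1CC[C@](C#N)(c2cc(Br)ccc2OC(C)(C)C)C=C1
F8 | step 9 | (2Z)-3-[(1S)-1-[2-tert-butoxy-5-(4,4,5,5-tetramethyl-1,3,2-dioxaborolan-2-yl)phenyl]-4-[(tert-butyldimethylsilyl)oxy]cyclohex-3-en-1-yl]-N-(4,4-diethoxybutyl)prop-2-enamide | CC(C)(C)[Si](C)(C)OC1=CC[C@@](/C=C\C(=O)NCCCC(OCC)OCC)(c2cc(B3OC(C)(C)C(C)(C)O3)ccc2OC(C)(C)C)CC1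
F9 | step 9 | tert-butyl N-{3-[(2Z)-3-iodoprop-2-enamido]propyl}carbamate | CC(C)(C)OC(=O)NCCCNC(=O)/C=C\I
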